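The cyclohexenone ring is cut at C1–C6 and C4–C5, a [4+2] retron whose two-carbon partner is a 1,1-disubstituted alkene already bearing the allyl group and the complete side chain. The feature exploited is the 1,4-relation of the benzylic oxygen on C1′ to carbonyl carbon C1 (O–C1′–C2′–C6–C1): C1 starts as the carbonyl carbon of an ester on that oxygen. Enolisation gives an (E)-4-methoxy silyl ketene acetal diene, so the precursor is an acyclic 1,3,8-nonatriene. Its intramolecular Diels–Alder reaction forms both bonds, sets quaternary C6 and C4 from the C1′/C2′ pair, and fluoride collapses the bicyclic silyl ketal to megaphone, which is acetylated.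

Key step: step 7

Locants: ring C1 (C=O), C2=C3, C4 (CH–OCH3), C5 (CH2), C6 (quaternary). Side chain C1′ (benzylic CH–O), C2′ (CH–CH3).
Assumption: (R)-TRIP is taken to direct allyl transfer to the Re face of an aryl aldehyde, as it does for simple allyl and crotyl pinacol boronates. If the sense were opposite, the antipodal catalyst would be used.

Step 1
Reactants: 1 chloroprene (2-chlorobuta-1,3-diene); 2 allyl bromide
Product: 4 3-methylidenehexa-1,5-diene, via buta-1,3-dien-2-ylmagnesium chloride 3 (not isolated)
Conditions: Mg, ZnCl2 (cat.), BrCH2CH2Br (activator), THF, reflux; then 2, Li2CuCl4 (cat.), 0 °C to rt; distillation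
Reagents that add atoms: magnesium, [Mg] (stays only in 3)
Why: Grignard formation from the vinylic chloride followed by copper-catalysed cross-coupling with an allylic bromide is a known entry to 2-substituted butadienes and creates no stereocentre.

Step 2
Reactants: 4 3-methylidenehexa-1,5-diene
Product: 5 2-[(2E)-2-ethylidenepent-4-en-1-yl]-4,4,5,5-tetramethyl-1,3,2-dioxaborolane (CH3 cis to CH2B)
Conditions: HBpin (1.05 equiv), Ni(cod)2 (2.5 mol %), PCy3 (2.5 mol %), toluene, rt
Reagents that add atoms: pinacolborane, [H]B1OC(C)(C)C(C)(C)O1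
Why: Nickel-catalysed 1,4-hydroboration of a 2-substituted 1,3-diene: zerovalent nickel binds only the conjugated diene in its s-cis form, hydrogen should go to the terminus of the unsubstituted vinyl group and boron to the CH2 next to the branched carbon, so that CH3 and CH2B end cis on the new trisubstituted alkene and the isolated allyl alkene stays untouched.

Step 3
Reactants: 5 allylic boronate; 6 3,4,5-trimethoxybenzaldehyde
Product: 8 (1R,2S)-2-methyl-3-methylidene-1-(3,4,5-trimethoxyphenyl)hex-5-en-1-ol, via pinacol borate ester 7 (not isolated)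
Conditions: (R)-TRIP (3,3′-bis(2,4,6-triisopropylphenyl)-BINOL hydrogen phosphate, 5 mol %), 4 Å MS, toluene, −30 °C; aq. NaHCO3 work-up
Reagents that add atoms: none
Why: Chiral phosphoric acid catalysed allylboration through a closed chair transition state: the CH3-cis-to-CH2B geometry of 5 translates into the syn (1R,2S) relation, and the catalyst, hydrogen-bonded to a boronate oxygen and the formyl hydrogen, selects the Re face of 6 and thereby sets C1′ as R.

Step 4
Reactants: 9 (E)-4-methoxybut-3-en-2-one
Product: 12 (E)-1-diazo-4-methoxybut-3-en-2-one, via lithium enolate 10 (not isolated), via trifluoroacetyl diketone 11 (not isolated)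
Conditions: LiN(SiMe3)2, THF, −78 °C; CF3CO2CH2CF3; AcOH; then MsN3, Et3N, H2O, MeCN, rt
Reagents that add atoms: methanesulfonyl azide, CS(=O)(=O)N=[N+]=[N-]; 2,2,2-trifluoroethyl trifluoroacetate, O=C(OCC(F)(F)F)C(F)(F)F (stays only in 11); lithium hexamethyldisilazide, [Li]N([Si](C)(C)C)[Si](C)(C)C (lithium stays only in 10)
Why: Regitz-type detrifluoroacetylative diazo transfer: kinetic enolisation occurs only at the methyl group, transient trifluoroacetylation activates this carbon for diazo transfer from MsN3 with loss of the trifluoroacetyl group, and the E enol ether is not touched.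

Step 5
Reactants: 8 homoallylic alcohol; 12 diazoketone
Product: 14 (1R,2S)-2-methyl-3-methylidene-1-(3,4,5-trimethoxyphenyl)hex-5-en-1-yl (E)-4-methoxybut-3-enoate, via vinylketene 13 (not isolated)
Conditions: hν (365 nm LED), 12 (1.5 equiv, slow addition), i-Pr2NEt (0.2 equiv), CH2Cl2, 0 °C
Reagents that add atoms: none
Why: Photochemical Wolff rearrangement (Arndt–Eistert logic) gives the (E)-vinylketene 13, which the secondary alcohol captures at the ketene carbon under amine catalysis to give the β,γ-unsaturated ester, while no bond to C1′ or C2′ is broken and the enol ether geometry is carried over from 9.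

Step 6
Reactants: 14 ester
Product: 16 (1Z,3E)-silyl ketene acetal diene: tert-butyl{[(1Z,3E)-4-methoxy-1-{[(1R,2S)-2-methyl-3-methylidene-1-(3,4,5-trimethoxyphenyl)hex-5-en-1-yl]oxy}buta-1,3-dien-1-yl]oxy}dimethylsilane, via lithium dienolate 15 (not isolated)
Conditions: LiN(i-Pr)2 (1.1 equiv), THF–DMPU 4:1, −78 °C; TBSCl, −78 to 0 °C; pentane, cold pH 7 buffer, used crude
Reagents that add atoms: tert-butyldimethylsilyl chloride, CC(C)(C)[Si](C)(C)Cl; lithium diisopropylamide, [Li]N(C(C)C)C(C)C (lithium stays only in 15)
Why: Ireland-type kinetic enolisation and O-silylation: the doubly activated α-CH2 is the only acidic site, the dipolar cosolvent favours the enolate with O-metal cis to the vinyl residue so that silicon ends inside and the tether oxygen outside on the diene terminus, and no stereocentre is touched.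

Step 7
Reactants: 16 silyl ketene acetal triene
Product: 18 megaphone, (4R,6R)-6-[(1R,2S)-1-hydroxy-1-(3,4,5-trimethoxyphenyl)propan-2-yl]-4-methoxy-6-(prop-2-en-1-yl)cyclohex-2-en-1-one, via bicyclic silyl ketal 17 (not isolated)
Conditions: toluene (0.05 M), BHT (cat.), 10 kbar, 75 °C, 48 h; then HF·pyridine, THF, 0 °C
Reagents that add atoms: none
Why: Concerted suprafacial [4+2] cycloaddition: the diene termini of 16, the ketene acetal carbon (future C1) and the methoxy-bearing carbon (future C4), bond to the substituted carbon (future C6) and the CH2 (future C5) of the 1,1-disubstituted alkene, and fluoride then collapses silyl ketal 17 to the C1 ketone while the ring oxygen leaves as the free C1′ hydroxyl. The closest known reactions are the type 1 intramolecular Diels–Alder cyclisations of unactivated 1,3,8-nonatrienes, thermal or under pressure, and the cycloadditions of 1,1-dioxygenated dienes; pressure is chosen because the dienophile is unactivated and the strongly negative activation volume should let the reaction run near 75 °C, below the onset of benzyl-Claisen shift, silyl migration and C–O ionisation. Two rings close: the cyclohexene by the six-electron pericyclic closure and, fused to it along C1–C6, the tetrahydrofuran defined by the three-atom O–C1′–C2′ tether (five-membered, exo to the alkene), which also fixes the regiochemistry. C6 is controlled by C2′: A(1,2) strain keeps the C2′ hydrogen next to the allyl CH2, so the tether can bring the diene only onto the alkene face that places C5 cis to the C2′ methyl group on the new tetrahydrofuran, which is the 6R configuration. C4 is controlled by the E enol ether (methoxy outside) together with the tether-endo, cis-fused transition state, preferred because the inside OTBS group then lies next to the slim exo allyl group and not next to the branched tether, so that OCH3 ends cis to the side chain (4R); the ketal carbon is a transient stereocentre that is erased. The step needs chemoselectivity between two alkenes and this is secured by ring size, since the terminal allyl alkene could only react through a seven-membered tether ring.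

Step 8
Reactants: 18 megaphone
Product: 19 megaphone acetate, (1R,2S)-2-[(1R,5R)-5-methoxy-2-oxo-1-(prop-2-en-1-yl)cyclohex-3-en-1-yl]-1-(3,4,5-trimethoxyphenyl)propyl acetate
Conditions: Ac2O, pyridine, DMAP (cat.), CH2Cl2, rt
Reagents that add atoms: acetic anhydride, CC(=O)OC(C)=O
Why: DMAP-catalysed acylation of the only hydroxyl group proceeds with retention at C1′ because the C–O bond is not broken.

Compound list
1 | chloroprene | C=CC(Cl)=C | starting material
2 | allyl bromide | C=CCBr | starting material
3 | buta-1,3-dien-2-ylmagnesium chloride | C=CC(=C)[Mg]Cl | intermediate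
4 | 3-methylidenehexa-1,5-diene | C=CCC(=C)C=C | intermediate
5 | 2-[(2E)-2-ethylidenepent-4-en-1-yl]-4,4,5,5-tetramethyl-1,3,2-dioxaborolane | C/C=C(/CC=C)CB1OC(C)(C)C(C)(C)O1 | intermediate
6 | 3,4,5-trimethoxybenzaldehyde | COc1cc(C=O)cc(OC)c1OC | starting material
7 | pinacol borate ester of 8 | C=CCC(=C)[C@H](C)[C@@H](OB1OC(C)(C)C(C)(C)O1)c1cc(OC)c(OC)c(OC)c1 | intermediate
8 | (1R,2S)-2-methyl-3-methylidene-1-(3,4,5-trimethoxyphenyl)hex-5-en-1-ol | C=CCC(=C)[C@H](C)[C@@H](O)c1cc(OC)c(OC)c(OC)c1 | intermediate
9 | (E)-4-methoxybut-3-en-2-one | CO/C=C/C(C)=O | starting material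
10 | lithium enolate of 9 | CO/C=C/C(=C)[O-].[Li+] | intermediate
11 | (E)-1,1,1-trifluoro-6-methoxyhex-5-ene-2,4-dione | CO/C=C/C(=O)CC(=O)C(F)(F)F | intermediate
12 | (E)-1-diazo-4-methoxybut-3-en-2-one | CO/C=C/C(=O)C=[N+]=[N-] | intermediate
13 | (E)-4-methoxybuta-1,3-dien-1-one (vinylketene) | CO/C=C/C=C=O | intermediate
14 | (E)-4-methoxybut-3-enoate of 8 | C=CCC(=C)[C@H](C)[C@@H](OC(=O)C/C=C/OC)c1cc(OC)c(OC)c(OC)c1 | intermediate
15 | lithium dienolate of 14 | C=CCC(=C)[C@H](C)[C@@H](O/C([O-])=C/C=C/OC)c1cc(OC)c(OC)c(OC)c1.[Li+] | intermediate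
16 | (1Z,3E)-TBS ketene acetal of 14 | C=CCC(=C)[C@H](C)[C@@H](O/C(O[Si](C)(C)C(C)(C)C)=C/C=C/OC)c1cc(OC)c(OC)c(OC)c1 | intermediate
17 | (2R,3S,3aR,5R,7aS)-3a-allyl-7a-(tert-butyldimethylsilyloxy)-5-methoxy-3-methyl-2-(3,4,5-trimethoxyphenyl)-2,3,3a,4,5,7a-hexahydro-1-benzofuran (cis-fused) | C=CC[C@@]12[C@H](C)[C@H](c3cc(OC)c(OC)c(OC)c3)O[C@]1(O[Si](C)(C)C(C)(C)C)C=C[C@H](OC)C2 | intermediate
18 | megaphone | C=CC[C@]1([C@H](C)[C@@H](O)c2cc(OC)c(OC)c(OC)c2)C[C@@H](OC)C=CC1=O | intermediate
19 | megaphone acetate | C=CC[C@]1([C@H](C)[C@@H](OC(C)=O)c2cc(OC)c(OC)c(OC)c2)C[C@@H](OC)C=CC1=O | target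

Total step count: 8. Longest linear sequence: 7 (steps 1, 2, 3, 5, 6, 7, 8).

Steps most likely to fail

**Step 7 (key step).** The cycloaddition may be too slow on the unactivated, 1,1-disubstituted alkene. In that case [3,3] shift of the benzyl ketene acetal into the electron-rich arene, oxygen-to-carbon silyl migration or ionisation of the benzylic C–O bond could take over. Endo/exo and facial control may also be poor.

**Step 2.** Hydrogen and boron may be delivered with the wrong regiochemistry, or a nickel hydride may move the skipped double bond into conjugation.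

In the fallback the C1′/C2′ pair is made by an aldol reaction and the diene is built afterwards. It sets out from 6 and comes back at 8. An Evans syn aldol reaction of (R)-4-benzyl-3-propionyloxazolidin-2-one (Bu2BOTf, Et3N) with 6 gives the syn aldol imide F1. MeONHMe·HCl/AlMe3 gives the Weinreb amide F2, and TBSOTf/2,6-lutidine gives the silyl ether F3. Allylmagnesium bromide gives the β,γ-unsaturated ketone F4. Me3SiCH2MgCl/CeCl3 adds without enolisation to give the β-hydroxysilane F5. Aqueous HF in MeCN then brings about Peterson elimination and loss of the TBS group in one pot to give 8.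

**Step 5.** Capture of the ketene by the hindered secondary alcohol may be slower than dimerisation or ring closure of the ketene, and the amine may shift the double bond into conjugation.

The fallback replaces ketene capture by a C–C coupling. It sets out from 8 and comes back at 14. Bromoacetyl bromide/pyridine gives the bromoacetate F6. Suzuki–Miyaura coupling with (E)-2-(2-methoxyvinyl)-4,4,5,5-tetramethyl-1,3,2-dioxaborolane (Pd(PPh3)4, K3PO4, THF–H2O) joins the methoxyvinyl group to the α-carbon with retention of the E geometry.

Further compounds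
F1 | step 2 | (R)-4-benzyl-3-[(2R,3R)-3-hydroxy-2-methyl-3-(3,4,5-trimethoxyphenyl)propanoyl]oxazolidin-2-one | O=C([C@H](C)[C@@H](O)c1cc(OC)c(OC)c(OC)c1)N1C(=O)OC[C@H]1Cc1ccccc1
F2 | step 2 | (2R,3R)-3-hydroxy-N-methoxy-N,2-dimethyl-3-(3,4,5-trimethoxyphenyl)propanamide | CON(C)C(=O)[C@H](C)[C@@H](O)c1cc(OC)c(OC)c(OC)c1
F3 | step 2 | TBS ether of F2 | CON(C)C(=O)[C@H](C)[C@@H](O[Si](C)(C)C(C)(C)C)c1cc(OC)c(OC)c(OC)c1
F4 | step 2 | (1R,2R)-1-(tert-butyldimethylsilyloxy)-2-methyl-1-(3,4,5-trimethoxyphenyl)hex-5-en-3-one | C=CCC(=O)[C@H](C)[C@@H](O[Si](C)(C)C(C)(C)C)c1cc(OC)c(OC)c(OC)c1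
F5 | step 2 | β-hydroxysilane from F4 (both epimers at the new carbinol carbon) | C=CCC(O)(C[Si](C)(C)C)[C@H](C)[C@@H](O[Si](C)(C)C(C)(C)C)c1cc(OC)c(OC)c(OC)c1
F6 | step 5 | (1R,2S)-2-methyl-3-methylidene-1-(3,4,5-trimethoxyphenyl)hex-5-en-1-yl bromoacetate | C=CCC(=C)[C@H](C)[C@@H](OC(=O)CBr)c1cc(OC)c(OC)c(OC)c1
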